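**Plan**
- Core numbering follows spiro[4.5]decane: C-1 secondary carbinol, C-2 side-chain carbon, C-5 spiro centre, C-6 hydroxypropyl carbon, C-7 alkylidene carbon, C-10 tertiary carbinol.
- Cuts, last-made first: the triene side chain at its trisubstituted alkene and at the C-2–C bond (through a cis-fused γ-lactone on the C-1 oxygen); then the enal back to a C-7 acetyl group.
- Enabling feature: the 3-hydroxypropyl chain on C-6 and the three-carbon unit on C-7 are the two ends of a six-membered ring cut between the chain terminus and the methyl-bearing carbon. Re-joining them gives a methylcyclohexene fused at C-6/C-7, a Diels–Alder adduct. The C-10 oxygen and the C-6 chain are cis-1,3 on the cyclohexane, so one carbonyl carbon can tie the dienophile to that oxygen.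
- Forward: cyclopentane → quaternary C-5 ([2,3] shift) → C-10 carbinol → unsaturated δ-lactone (ring-closing metathesis) → diene → cycloaddition closing the cyclohexane and the temporary cyclohexene together → tether carbon excised → ozonolysis → enal → C-2 lactone (C–H insertion) → olefination → reduction, deprotection.
- Stereochemistry: C-1 from (1R,2R)-cyclopentanediol; C-5 by the sigmatropic shift anti to the ether; C-10 by chelation-controlled methyl addition; C-6 by the lactone bridge in the cycloaddition; C-2 by the cis ring fusion of the insertion; enal E from the chair [3,3] shift; side chain 2Z from a Still–Gennari-type olefination and 4E from the Heck-made dienal.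

Key step: step 16

Remark: an open-chain vinyl dienophile would have no reliable facial control at C-6, so the dienophile is tied to the C-10 oxygen as a lactone whose carbonyl carbon is removed in steps 17–18; acid 35 and Grignard solution 11 are taken as catalogue reagents.

**Route**

Step 1
Reactants: 1 (1R,2R)-cyclopentane-1,2-diol
Product: 2 (1R,2R)-2-(4-methoxybenzyloxy)cyclopentan-1-ol
Conditions: NaH (1.0 equiv), THF, 0 °C; 4-MeOC6H4CH2Cl, Bu4NI (cat.), 0 °C → rt
Reagents that add atoms: 4-methoxybenzyl chloride, COc1ccc(CCl)cc1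
Why: Williamson etherification of the monosodium alkoxide of a C2-symmetric diol, where either hydroxyl gives the same mono-ether and no stereocentre is touched.

Step 2
Reactants: 2 mono-ether
Product: 3 (2R)-2-(4-methoxybenzyloxy)cyclopentan-1-one
Conditions: Dess–Martin periodinane, NaHCO3, CH2Cl2, 0 °C → rt
Reagents that add atoms: none
Why: Dess–Martin oxidation under buffered, non-basic conditions should leave the α-alkoxy stereocentre intact.

Step 3
Reactants: 3 ketone; 4 triethyl phosphonoacetate
Product: 5 ethyl (2E)-[(2R)-2-(4-methoxybenzyloxy)cyclopentylidene]acetate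
Conditions: NaH, THF, 0 °C; then 3, 0 °C → rt
Reagents that add atoms: none
Why: Horner–Wadsworth–Emmons olefination of a reactive cyclopentanone at 0 °C should outrun enolisation; the E isomer is expected, and either geometry serves in step 6.

Step 4
Reactants: 5 enoate
Product: 6 (2E)-2-[(2R)-2-(4-methoxybenzyloxy)cyclopentylidene]ethan-1-ol
Conditions: iBu2AlH (2.2 equiv), CH2Cl2, −78 °C
Reagents that add atoms: none
Why: 1,2-reduction of an α,β-unsaturated ester to the allylic alcohol by iBu2AlH is standard and leaves the benzylic ether alone.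

Step 5
Reactants: 6 allylic alcohol
Product: 7 tributylstannylmethyl ether of 6
Conditions: KH, THF, 0 °C; Bu3SnCH2I, rt
Reagents that add atoms: tributyl(iodomethyl)stannane, CCCC[Sn](CCCC)(CCCC)CI
Why: Williamson O-alkylation of the potassium alkoxide with the primary iodide gives the precursor for the Wittig–Still rearrangement.

Step 6
Reactants: 7 stannylmethyl ether
Product: 9 [(1R,2R)-1-ethenyl-2-(4-methoxybenzyloxy)cyclopentyl]methanol, via lithiomethyl ether 8 (not isolated)
Conditions: n-BuLi, THF, −78 → −40 °C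
Reagents that add atoms: none
Why: Tin–lithium exchange triggers the [2,3]-Wittig–Still rearrangement; the carbanion should bond to the ring carbon on the face anti to the neighbouring ether, setting the quaternary C-5 with the vinyl group cis to the ether.

Step 7
Reactants: 9 neopentyl alcohol
Product: 10 (1S,2R)-1-ethenyl-2-(4-methoxybenzyloxy)cyclopentane-1-carbaldehyde
Conditions: Dess–Martin periodinane, NaHCO3, CH2Cl2, rt
Reagents that add atoms: none
Why: Dess–Martin oxidation of a primary alcohol to a non-enolisable aldehyde, so the quaternary centre cannot epimerise.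

Step 8
Reactants: 10 aldehyde; 11 [2-(1,3-dioxolan-2-yl)ethyl]magnesium bromide
Product: 12 secondary alcohol (both carbinol epimers)
Conditions: THF, −78 → 0 °C
Reagents that add atoms: none
Why: Grignard addition to an unhindered formyl group; the new carbinol centre is oxidised away in the next step.

Step 9
Reactants: 12 secondary alcohol
Product: 13 ketone
Conditions: Dess–Martin periodinane, NaHCO3, CH2Cl2, rt
Reagents that add atoms: none
Why: Dess–Martin oxidation tolerates the acetal, the vinyl group and the benzylic ether.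

Step 10
Reactants: 13 ketone
Product: 14 (2S)-tertiary alcohol
Conditions: MeMgBr (3 equiv), CH2Cl2/Et2O, −78 °C
Reagents that add atoms: methylmagnesium bromide, C[Mg]Br
Why: Chelation-controlled Grignard addition: magnesium bridges the ether oxygen and the ketone in a six-membered chelate with the vinyl group axial, and methyl should add anti to it, giving the C-10 configuration of the target.

Step 11
Reactants: 14 tertiary alcohol; 15 prop-2-enoyl chloride
Product: 16 tertiary acrylate
Conditions: KN(SiMe3)2, THF, −78 °C; then 15, −78 → 0 °C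
Reagents that add atoms: none
Why: O-acylation of the pre-formed potassium alkoxide is the usual way to esterify a hindered tertiary alcohol.

Step 12
Reactants: 16 acrylate
Product: 17 α,β-unsaturated δ-lactone (7-oxaspiro[4.5]dec-9-en-8-one)
Conditions: second-generation Hoveyda–Grubbs catalyst, RuCl2(=CH-C6H4-2-OiPr)(H2IMes) (10 mol %), PhMe, 80 °C
Reagents that add atoms: none
Why: Ring-closing metathesis of an acrylate with a vinyl group to a 5,6-dihydropyran-2-one; the six-membered ring forces the Z enoate, and the two fully substituted ring carbons favour closure.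

Step 13
Reactants: 17 lactone acetal
Product: 18 lactone aldehyde
Conditions: PPTS, acetone/H2O (9:1), 55 °C
Reagents that add atoms: water, O
Why: Mild acid-catalysed acetal hydrolysis that should spare the tertiary-alkyl lactone and the benzylic ether.

Step 14
Reactants: 18 aldehyde; 19 2-(triphenyl-λ5-phosphanylidene)propanal
Product: 20 (2E)-2-methyl enal
Conditions: PhMe, 90 °C
Reagents that add atoms: none
Why: Wittig reaction of a stabilised ylide gives the E trisubstituted enal and does not attack the lactone or the product enal.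

Step 15
Reactants: 20 enal
Product: 21 triene lactone, (1R,5S,6S)-1-(4-methoxybenzyloxy)-6-methyl-6-[(3E)-4-methylhexa-3,5-dien-1-yl]-7-oxaspiro[4.5]dec-9-en-8-one
Conditions: Ph3PCH3Br, KN(SiMe3)2, THF, 0 °C; then 20, −78 → 0 °C
Reagents that add atoms: methyltriphenylphosphonium bromide, C[P+](c1ccccc1)(c1ccccc1)c1ccccc1.[Br-]
Why: Wittig methylenation of the aldehyde, far faster than any reaction of the ylide with the hindered lactone, completes the (E)-diene.

Step 16
Reactants: 21 triene lactone
Product: 22 bridged Diels–Alder adduct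
Conditions: PhMe (0.01 M), BHT, 150 °C, sealed tube
Reagents that add atoms: none
Why: Thermal, concerted suprafacial [4+2] cycloaddition of a 1,7,9-decatriene whose (Z)-dienophile is held in an unsaturated δ-lactone; the closest known reaction type is the intramolecular Diels–Alder reaction of ester-activated decatrienes to octalins. The cyclohexane (C-5 to C-10) closes through the four-atom tether in a chair, the diene terminus reaching the enoate β-carbon from the axial C-10 chain so that the lactone becomes a bridge, and the cyclohexene closes as the diene spans both dienophile carbons on one face. C-6 is controlled by that bridge: the diene can reach only the lactone face carrying the chain, so the lactone α-carbon (the future first carbon of the hydroxypropyl chain) must end cis to the C-10 oxygen, which is the relation in the target; the lactone α-carbon and C-7 follow from suprafacial addition and the chair (cis ring fusion) and are erased later. The step needs π-facial selectivity at C-6 relative to C-5 and C-10, and the covalent C-10–O–C(=O) tether secures it. The lactone carbonyl lowers the dienophile LUMO, and the methyl on the inner diene carbon puts the larger HOMO coefficient on the tethered terminus, which bonds to the β-carbon, so about 150 °C should suffice.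

Step 17
Reactants: 22 bridged lactone
Product: 23 bridged lactol (both anomers)
Conditions: iBu2AlH (1.2 equiv), CH2Cl2, −78 °C
Reagents that add atoms: none
Why: Partial reduction of a lactone to the lactol at −78 °C, where the aluminium hemiacetal is stable until work-up.

Step 18
Reactants: 23 lactol
Product: 24 cis-fused octalin tertiary alcohol
Conditions: RhCl(PPh3)3 (1.1 equiv), PhCN, 130 °C
Reagents that add atoms: none
Why: Tsuji–Wilkinson decarbonylation of the hydroxy aldehyde in equilibrium with the lactol removes the tether carbon as CO, leaving CH2 at the former lactone α-carbon and the free C-10 hydroxyl.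

Step 19
Reactants: 24 tertiary alcohol
Product: 25 triethylsilyl ether
Conditions: Et3SiOSO2CF3, 2,6-lutidine, CH2Cl2, −78 → 0 °C
Reagents that add atoms: triethylsilyl trifluoromethanesulfonate, CC[Si](CC)(CC)OS(=O)(=O)C(F)(F)F
Why: Silyl triflates silylate hindered tertiary alcohols; the ether protects C-10–OH through the carbenoid step.

Step 20
Reactants: 25 octalin silyl ether
Product: 27 hydroxy ketone (C-6 3-hydroxypropyl; C-7 acetyl), via keto aldehyde 26 (not isolated)
Conditions: O3, CH2Cl2/MeOH (4:1), −78 °C (Sudan red end point); PPh3, −78 °C → rt; then NaBH4, −78 °C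
Reagents that add atoms: ozone, O=[O+][O-]
Why: Ozonolysis of the only alkene with reductive work-up, then chemoselective borohydride reduction of the aldehyde in the presence of the α-branched methyl ketone at −78 °C.

Step 21
Reactants: 27 hydroxy ketone
Product: 28 primary tert-butyldimethylsilyl ether
Conditions: tBuMe2SiCl, imidazole, CH2Cl2, 0 °C
Reagents that add atoms: tert-butyldimethylsilyl chloride, CC(C)(C)[Si](C)(C)Cl
Why: Standard silylation of a primary alcohol.

Step 22
Reactants: 28 methyl ketone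
Product: 30 α-hydroxy ketone (tertiary C-7 hydroxyl; C-7 epimers), via α-hydroperoxy ketone 29 (not isolated)
Conditions: KOtBu, O2, P(OEt)3, THF/tBuOH, −20 °C
Reagents that add atoms: dioxygen, O=O
Why: Enolate autoxidation under equilibrating conditions oxygenates the more substituted α-carbon, as in the 17-hydroxylation of 20-keto steroids; the phosphite reduces the hydroperoxide in situ.

Step 23
Reactants: 30 α-hydroxy ketone
Product: 31 tertiary allylic alcohol (C-7 hydroxyl and prop-1-en-2-yl)
Conditions: Ph3PCH3Br, KOtBu, PhMe, 80 °C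
Reagents that add atoms: methyltriphenylphosphonium bromide, C[P+](c1ccccc1)(c1ccccc1)c1ccccc1.[Br-]
Why: Wittig methylenation with excess salt-free ylide at 80 °C is the usual answer to hindered ketones and tolerates the free tertiary alkoxide.

Step 24
Reactants: 31 tertiary allylic alcohol
Product: 32 (E)-enal
Conditions: C5H5NH[CrO3Cl] (pyridinium chlorochromate), 4 Å sieves, CH2Cl2, rt
Reagents that add atoms: none
Why: Babler–Dauben oxidative transposition: [3,3] shift of the chromate ester then oxidation places the alkene at C-7 without regiochemical ambiguity, and a chair with the more substituted C-6 pseudo-equatorial should put the methyl cis to C-6 (E), which is also the expected thermodynamic isomer.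

Step 25
Reactants: 32 enal
Product: 33 enal 1,3-dioxolane
Conditions: Me3SiOCH2CH2OSiMe3, Me3SiOSO2CF3 (cat.), CH2Cl2, −78 → −20 °C
Reagents that add atoms: 1,2-bis(trimethylsilyloxy)ethane, C[Si](C)(C)OCCO[Si](C)(C)C
Why: Noyori acetalisation masks the enal against base and hydride without moving the double bond.

Step 26
Reactants: 33 benzylic ether
Product: 34 C-1 secondary alcohol
Conditions: DDQ, CH2Cl2/pH 7 buffer (10:1), 0 °C
Reagents that add atoms: none
Why: Oxidative cleavage of the 4-methoxybenzyl ether by DDQ spares silyl ethers, the acetal and the electron-poor-substituted alkene.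

Step 27
Reactants: 34 alcohol; 35 [bis(2,2,2-trifluoroethoxy)phosphoryl]acetic acid
Product: 36 phosphonoacetate ester
Conditions: DCC, DMAP (cat.), CH2Cl2, 0 °C → rt
Reagents that add atoms: none
Why: Steglich esterification of the only free hydroxyl.

Step 28
Reactants: 36 phosphonoacetate
Product: 37 α-diazo phosphonoacetate
Conditions: 4-AcNHC6H4SO2N3, DBU, MeCN, 0 °C
Reagents that add atoms: 4-acetamidobenzenesulfonyl azide, CC(=O)Nc1ccc(cc1)S(=O)(=O)N=[N+]=[N-]
Why: Regitz diazo transfer to a doubly activated methylene.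

Step 29
Reactants: 37 diazo ester
Product: 38 cis-fused α-phosphono γ-lactone
Conditions: Rh2(OAc)4 (2 mol %), (CH2Cl)2, 80 °C, slow addition
Reagents that add atoms: none
Why: Rhodium-carbenoid 1,5 C–H insertion into the C-2 methylene forms the γ-lactone with retention, and only the hydrogen cis to the ester oxygen can give the cis-fused bicycle, which sets C-2 with its carbon substituent cis to the C-1 oxygen.

Step 30
Reactants: 39 6-methylhept-5-en-2-one
Product: 40 6-methylhepta-1,5-dien-2-yl trifluoromethanesulfonate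
Conditions: LiN(iPr)2, THF, −78 °C; PhN(SO2CF3)2, −78 → 0 °C
Reagents that add atoms: N-phenylbis(trifluoromethanesulfonimide), O=S(=O)(N(c1ccccc1)S(=O)(=O)C(F)(F)F)C(F)(F)F
Why: Kinetic deprotonation of the methyl ketone at the methyl group and O-triflation give the terminal enol triflate.

Step 31
Reactants: 40 enol triflate; 41 prop-2-enal
Product: 42 (2E)-8-methyl-4-methylidenenona-2,7-dienal
Conditions: Pd(OAc)2 (5 mol %), PPh3, Et3N, DMF, 60 °C
Reagents that add atoms: none
Why: Heck vinylation of an enol triflate with acrolein gives the E dienal through syn insertion and syn β-hydride elimination.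

Step 32
Reactants: 38 phosphono lactone; 42 dienal
Product: 43 (Z)-α-alkylidene lactone
Conditions: KN(SiMe3)2, 18-crown-6, THF, −78 °C; then 42
Reagents that add atoms: none
Why: Still–Gennari-type Horner–Wadsworth–Emmons olefination: the trifluoroethyl phosphonate with a dissociated potassium counter-ion eliminates from the kinetic adduct, as known for α-phosphono lactones, placing the dienyl chain cis to the lactone carbonyl.

Step 33
Reactants: 43 alkylidene lactone
Product: 44 diol (C-1 hydroxyl and side-chain CH2OH)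
Conditions: iBu2AlH (5 equiv), CH2Cl2, −78 → 0 °C
Reagents that add atoms: none
Why: iBu2AlH reduces the conjugated lactone 1,2 to the allylic diol with the alkene geometry unchanged and leaves the acetal and silyl ethers in place.

Step 34
Reactants: 44 protected tetraol acetal
Product: 45 target
Conditions: HF (48 % aq.)/MeCN (1:19), 0 °C → rt
Reagents that add atoms: water, O
Why: Aqueous HF in acetonitrile is a mildly acidic global deprotection that cleaves both silyl ethers and hydrolyses the conjugated dioxolane to the enal.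

**Compound list**

1 | (1R,2R)-cyclopentane-1,2-diol | O[C@@H]1CCC[C@H]1O | starting material
2 | (1R,2R)-2-[(4-methoxyphenyl)methoxy]cyclopentan-1-ol | O[C@@H]1CCC[C@H]1OCc1ccc(OC)cc1 | intermediate
3 | (2R)-2-[(4-methoxyphenyl)methoxy]cyclopentan-1-one | O=C1CCC[C@H]1OCc1ccc(OC)cc1 | intermediate
4 | triethyl phosphonoacetate | CCOC(=O)CP(=O)(OCC)OCC | starting material
5 | ethyl (2E)-2-{(2R)-2-[(4-methoxyphenyl)methoxy]cyclopentylidene}acetate | CCOC(=O)/C=C1\CCC[C@H]1OCc1ccc(OC)cc1 | intermediate
6 | (2E)-2-{(2R)-2-[(4-methoxyphenyl)methoxy]cyclopentylidene}ethan-1-ol | OC/C=C1\CCC[C@H]1OCc1ccc(OC)cc1 | intermediate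
7 | tributyl[({(2E)-2-[(2R)-2-(4-methoxybenzyloxy)cyclopentylidene]ethyl}oxy)methyl]stannane | CCCC[Sn](CCCC)(CCCC)COC/C=C1\CCC[C@H]1OCc1ccc(OC)cc1 | intermediate
8 | [({(2E)-2-[(2R)-2-(4-methoxybenzyloxy)cyclopentylidene]ethyl}oxy)methyl]lithium | [Li]COC/C=C1\CCC[C@H]1OCc1ccc(OC)cc1 | intermediate (not isolated)
9 | [(1R,2R)-1-ethenyl-2-(4-methoxybenzyloxy)cyclopentyl]methanol (vinyl cis to the ether) | C=C[C@]1(CCC[C@H]1OCc1ccc(OC)cc1)CO | intermediate
10 | (1S,2R)-1-ethenyl-2-(4-methoxybenzyloxy)cyclopentane-1-carbaldehyde | C=C[C@]1(CCC[C@H]1OCc1ccc(OC)cc1)C=O | intermediate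
11 | [2-(1,3-dioxolan-2-yl)ethyl]magnesium bromide | Br[Mg]CCC1OCCO1 | starting material
12 | 3-(1,3-dioxolan-2-yl)-1-[(1R,2R)-1-ethenyl-2-(4-methoxybenzyloxy)cyclopentyl]propan-1-ol (carbinol epimers) | C=C[C@]1(CCC[C@H]1OCc1ccc(OC)cc1)C(O)CCC1OCCO1 | intermediate
13 | 3-(1,3-dioxolan-2-yl)-1-[(1S,2R)-1-ethenyl-2-(4-methoxybenzyloxy)cyclopentyl]propan-1-one | C=C[C@]1(CCC[C@H]1OCc1ccc(OC)cc1)C(=O)CCC1OCCO1 | intermediate
14 | (2S)-4-(1,3-dioxolan-2-yl)-2-[(1S,2R)-1-ethenyl-2-(4-methoxybenzyloxy)cyclopentyl]butan-2-ol | C=C[C@]1(CCC[C@H]1OCc1ccc(OC)cc1)[C@@](C)(O)CCC1OCCO1 | intermediate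
15 | prop-2-enoyl chloride | C=CC(=O)Cl | starting material
16 | (2S)-4-(1,3-dioxolan-2-yl)-2-[(1S,2R)-1-ethenyl-2-(4-methoxybenzyloxy)cyclopentyl]butan-2-yl prop-2-enoate | C=C[C@]1(CCC[C@H]1OCc1ccc(OC)cc1)[C@@](C)(OC(=O)C=C)CCC1OCCO1 | intermediate
17 | (1R,5S,6S)-6-[2-(1,3-dioxolan-2-yl)ethyl]-1-(4-methoxybenzyloxy)-6-methyl-7-oxaspiro[4.5]dec-9-en-8-one | O=C1C=C[C@]2(CCC[C@H]2OCc3ccc(OC)cc3)[C@](C)(CCC4OCCO4)O1 | intermediate
18 | 3-[(1R,5S,6S)-1-(4-methoxybenzyloxy)-6-methyl-8-oxo-7-oxaspiro[4.5]dec-9-en-6-yl]propanal | O=C1C=C[C@]2(CCC[C@H]2OCc3ccc(OC)cc3)[C@](C)(CCC=O)O1 | intermediate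
19 | 2-(triphenyl-λ5-phosphanylidene)propanal | CC(C=O)=P(c1ccccc1)(c1ccccc1)c1ccccc1 | starting material
20 | (2E)-5-[(1R,5S,6S)-1-(4-methoxybenzyloxy)-6-methyl-8-oxo-7-oxaspiro[4.5]dec-9-en-6-yl]-2-methylpent-2-enal | O=C1C=C[C@]2(CCC[C@H]2OCc3ccc(OC)cc3)[C@](C)(CC/C=C(\C)C=O)O1 | intermediate
21 | (1R,5S,6S)-1-(4-methoxybenzyloxy)-6-methyl-6-[(3E)-4-methylhexa-3,5-dien-1-yl]-7-oxaspiro[4.5]dec-9-en-8-one | O=C1C=C[C@]2(CCC[C@H]2OCc3ccc(OC)cc3)[C@](C)(CC/C=C(\C)C=C)O1 | intermediate
22 | Diels–Alder adduct: δ-lactone bridging the C-10 oxygen and the CH attached to C-6 across the new cyclohexane, methylcyclohexene cis-fused at C-6/C-7, spiro cyclopentane with the 4-methoxybenzyl ether | O=C1[C@@H]2CC=C(C)[C@@H]3CC[C@](C)(O1)[C@@]4(CCC[C@H]4OCc5ccc(OC)cc5)[C@H]23 | intermediate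
23 | lactol of 22 (lactone C=O reduced to CH–OH, both anomers) | OC1[C@@H]2CC=C(C)[C@@H]3CC[C@](C)(O1)[C@@]4(CCC[C@H]4OCc5ccc(OC)cc5)[C@H]23 | intermediate
24 | (2R)-2-(4-methoxybenzyloxy)-2',5'-dimethyl-3',4',4a',7',8',8a'-hexahydro-2'H-spiro[cyclopentane-1,1'-naphthalen]-2'-ol, cis-fused, hydroxyl cis to the ether-bearing ring carbon | C1CC[C@]2([C@@H]3CCC=C(C)[C@@H]3CC[C@]2(C)O)[C@@H]1OCc1ccc(OC)cc1 | intermediate
25 | triethylsilyl ether of 24 | C1CC[C@]2([C@@H]3CCC=C(C)[C@@H]3CC[C@]2(C)O[Si](CC)(CC)CC)[C@@H]1OCc1ccc(OC)cc1 | intermediate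
26 | 3-[(1R,5S,6R,7R,10S)-7-acetyl-1-(4-methoxybenzyloxy)-10-methyl-10-(triethylsilyloxy)spiro[4.5]decan-6-yl]propanal | C1CC[C@]2([C@H](CCC=O)[C@H](C(C)=O)CC[C@]2(C)O[Si](CC)(CC)CC)[C@@H]1OCc1ccc(OC)cc1 | intermediate (not isolated)
27 | 1-[(1R,5S,6R,7R,10S)-6-(3-hydroxypropyl)-1-(4-methoxybenzyloxy)-10-methyl-10-(triethylsilyloxy)spiro[4.5]decan-7-yl]ethan-1-one | C1CC[C@]2([C@H](CCCO)[C@H](C(C)=O)CC[C@]2(C)O[Si](CC)(CC)CC)[C@@H]1OCc1ccc(OC)cc1 | intermediate
28 | tert-butyldimethylsilyl ether of 27 (at the primary hydroxyl) | C1CC[C@]2([C@H](CCCO[Si](C)(C)C(C)(C)C)[C@H](C(C)=O)CC[C@]2(C)O[Si](CC)(CC)CC)[C@@H]1OCc1ccc(OC)cc1 | intermediate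
29 | 7-hydroperoxy derivative of 28 (C-7 epimers) | C1CC[C@]2([C@H](CCCO[Si](C)(C)C(C)(C)C)C(OO)(C(C)=O)CC[C@]2(C)O[Si](CC)(CC)CC)[C@@H]1OCc1ccc(OC)cc1 | intermediate (not isolated)
30 | 7-hydroxy derivative of 28 (7-acetyl-7-hydroxy, C-7 epimers) | C1CC[C@]2([C@H](CCCO[Si](C)(C)C(C)(C)C)C(O)(C(C)=O)CC[C@]2(C)O[Si](CC)(CC)CC)[C@@H]1OCc1ccc(OC)cc1 | intermediate
31 | 7-hydroxy-7-(prop-1-en-2-yl) analogue of 30 (C-7 epimers) | C1CC[C@]2([C@H](CCCO[Si](C)(C)C(C)(C)C)C(O)(C(C)=C)CC[C@]2(C)O[Si](CC)(CC)CC)[C@@H]1OCc1ccc(OC)cc1 | intermediate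
32 | (2E)-2-[(1R,5S,6R,10S)-6-[3-(tert-butyldimethylsilyloxy)propyl]-1-(4-methoxybenzyloxy)-10-methyl-10-(triethylsilyloxy)spiro[4.5]decan-7-ylidene]propanal | C1CC[C@]2([C@H](CCCO[Si](C)(C)C(C)(C)C)/C(=C(\C)C=O)CC[C@]2(C)O[Si](CC)(CC)CC)[C@@H]1OCc1ccc(OC)cc1 | intermediate
33 | 1,3-dioxolane acetal of 32 | C1CC[C@]2([C@H](CCCO[Si](C)(C)C(C)(C)C)/C(=C(\C)C3OCCO3)CC[C@]2(C)O[Si](CC)(CC)CC)[C@@H]1OCc1ccc(OC)cc1 | intermediate
34 | C-1 alcohol from 33 (4-methoxybenzyl removed) | C1CC[C@]2([C@H](CCCO[Si](C)(C)C(C)(C)C)/C(=C(\C)C3OCCO3)CC[C@]2(C)O[Si](CC)(CC)CC)[C@@H]1O | intermediate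
35 | [bis(2,2,2-trifluoroethoxy)phosphoryl]acetic acid | OC(=O)CP(=O)(OCC(F)(F)F)OCC(F)(F)F | starting material
36 | C-1 [bis(2,2,2-trifluoroethoxy)phosphoryl]acetate of 34 | C1CC[C@]2([C@H](CCCO[Si](C)(C)C(C)(C)C)/C(=C(\C)C3OCCO3)CC[C@]2(C)O[Si](CC)(CC)CC)[C@@H]1OC(=O)CP(=O)(OCC(F)(F)F)OCC(F)(F)F | intermediate
37 | α-diazo derivative of 36 | C1CC[C@]2([C@H](CCCO[Si](C)(C)C(C)(C)C)/C(=C(\C)C3OCCO3)CC[C@]2(C)O[Si](CC)(CC)CC)[C@@H]1OC(=O)C(=[N+]=[N-])P(=O)(OCC(F)(F)F)OCC(F)(F)F | intermediate
38 | cis-fused γ-lactone on C-1–O/C-2 bearing the phosphonate on its α-carbon (α-epimers) | O=C1O[C@@H]2[C@H](C1P(=O)(OCC(F)(F)F)OCC(F)(F)F)CC[C@]23[C@H](CCCO[Si](C)(C)C(C)(C)C)/C(=C(\C)C4OCCO4)CC[C@]3(C)O[Si](CC)(CC)CC | intermediate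
39 | 6-methylhept-5-en-2-one | CC(=O)CCC=C(C)C | starting material
40 | 6-methylhepta-1,5-dien-2-yl trifluoromethanesulfonate | C=C(OS(=O)(=O)C(F)(F)F)CCC=C(C)C | intermediate
41 | prop-2-enal | C=CC=O | starting material
42 | (2E)-8-methyl-4-methylidenenona-2,7-dienal | O=C/C=C/C(=C)CCC=C(C)C | intermediate
43 | (Z)-α-[(2E)-8-methyl-4-methylidenenona-2,7-dienylidene] lactone from 38 (chain cis to the lactone carbonyl) | O=C1O[C@@H]2[C@H](/C1=C/C=C/C(=C)CCC=C(C)C)CC[C@]23[C@H](CCCO[Si](C)(C)C(C)(C)C)/C(=C(\C)C4OCCO4)CC[C@]3(C)O[Si](CC)(CC)CC | intermediate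
44 | target carrying the C-10 triethylsilyl ether, the primary tert-butyldimethylsilyl ether and the enal dioxolane | C=C(/C=C/C=C(\CO)[C@@H]1CC[C@]2([C@H](CCCO[Si](C)(C)C(C)(C)C)/C(=C(\C)C3OCCO3)CC[C@]2(C)O[Si](CC)(CC)CC)[C@@H]1O)CCC=C(C)C | intermediate
45 | (2E)-2-[(1R,2S,5S,6R,10S)-1,10-dihydroxy-2-[(2Z,4E)-1-hydroxy-10-methyl-6-methylideneundeca-2,4,9-trien-2-yl]-6-(3-hydroxypropyl)-10-methylspiro[4.5]decan-7-ylidene]propanal | C=C(/C=C/C=C(\CO)[C@@H]1CC[C@]2([C@H](CCCO)/C(=C(\C)C=O)CC[C@]2(C)O)[C@@H]1O)CCC=C(C)C | target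

**Step count and risks**

Total: 34 steps. Longest linear sequence: 32 steps (steps 1–29 and 32–34).

Most likely to fail:

1. Step 12. The catalyst may fail to initiate on either alkene (a vinyl group on a quaternary carbon and an electron-poor acrylate on a tertiary oxygen), so ring closure loses to catalyst decay; the hindered acylation before it shares the risk. The fallback sets out from 14 and returns at 17 without 16. Ozonolysis of the vinyl group (O3, CH2Cl2/MeOH, −78 °C; PPh3) would give the hydroxy aldehyde F1. A Z-selective Ando olefination with ethyl (diphenoxyphosphoryl)acetate (NaI, DBU, THF, 0 °C) would give the (Z)-enoate F2, which should close onto the tertiary hydroxyl to lactone 17 on warming with catalytic TsOH.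

2. Step 18. The bridged lactol may stay closed so that rhodium cannot insert into the aldehyde C–H bond, or the alkylrhodium hydride may lose a β-hydrogen to give an alkene. The fallback sets out from 22 and returns at 24 without 23. Saponification (LiOH, THF/MeOH/H2O, 60 °C) would give the hydroxy acid F3 as its carboxylate. Photoredox hydrodecarboxylation (9-mesityl-10-methylacridinium tetrafluoroborate, (PhS)2, iPr2NEt, CF3CH2OH, blue light) would then replace the carboxyl by hydrogen.

3. Step 29. Insertion may go into the allylic tertiary C-6–H bond (δ-lactone) instead of the C-2 methylene, or the acceptor-substituted carbenoid may dimerise. The fallback sets out from 34 and returns at 38 by enolate chemistry. Dess–Martin oxidation would give the cyclopentanone F4. Alkylation (LiN(SiMe3)2, methyl bromoacetate) would give the keto ester F5 as equilibrating C-2 epimers. Reduction with LiBH(sBu)3, hydride entering anti to the new substituent, and acidic work-up would close only the cis hydroxy ester to the γ-lactone F6, which is separated from epimeric material. Phosphorylation and base-induced phosphate-to-phosphonate shift (LiN(iPr)2, ClP(O)(OCH2CF3)2, then LiN(iPr)2) would give 38.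

**Further compounds**

F1 | step 12 | 1-[(2S)-4-(1,3-dioxolan-2-yl)-2-hydroxybutan-2-yl]-2-(4-methoxybenzyloxy)cyclopentane-1-carbaldehyde, ring centres as in 14 | O=C[C@]1(CCC[C@H]1OCc1ccc(OC)cc1)[C@@](C)(O)CCC1OCCO1
F2 | step 12 | ethyl (2Z)-3-{1-[(2S)-4-(1,3-dioxolan-2-yl)-2-hydroxybutan-2-yl]-2-(4-methoxybenzyloxy)cyclopentyl}prop-2-enoate, ring centres as in 14 | CCOC(=O)/C=C\[C@]1(CCC[C@H]1OCc1ccc(OC)cc1)[C@@](C)(O)CCC1OCCO1
F3 | step 18 | hydroxy acid from opening the lactone of 22 (CO2H on the carbon attached to C-6, free C-10 hydroxyl) | OC(=O)[C@@H]2CC=C(C)[C@@H]3CC[C@](C)(O)[C@@]4(CCC[C@H]4OCc5ccc(OC)cc5)[C@H]23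
F4 | step 29 | C-1 ketone from 34 | C1CC[C@]2([C@H](CCCO[Si](C)(C)C(C)(C)C)/C(=C(\C)C3OCCO3)CC[C@]2(C)O[Si](CC)(CC)CC)C1=O
F5 | step 29 | methyl 2-(C-1-oxo-spirodecan-2-yl)acetate from F4 (C-2 epimers) | COC(=O)CC1CC[C@]2([C@H](CCCO[Si](C)(C)C(C)(C)C)/C(=C(\C)C3OCCO3)CC[C@]2(C)O[Si](CC)(CC)CC)C1=O
F6 | step 29 | cis-fused γ-lactone on C-1–O/C-2 without the phosphonate | O=C1O[C@@H]2[C@H](C1)CC[C@]23[C@H](CCCO[Si](C)(C)C(C)(C)C)/C(=C(\C)C4OCCO4)CC[C@]3(C)O[Si](CC)(CC)CC
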